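(The constants come from no measurement; the result is computed.)

4 questions are put to one catalytic flask in two charges, summer and noon, which differ in second substrate.

- summer: starting material 5.0 × 10⁻⁴ M; second substrate 1.00 mM; coupling partner 0.500 mM; free catalyst 5.0 µM; time 40 s
- noon: starting material 5.0 × 10⁻⁴ M; second substrate 3.00 mM; coupling partner 0.500 mM; free catalyst 5.0 µM; time 40 s

    starting material + free catalyst ⇌ catalyst intermediate A (K1 = 1200 /M, k1 = 26000 /M/s)
    coupling partner + catalyst intermediate A → free catalyst + target (k2 = 29000 /M/s)
    second substrate + free catalyst ⇌ catalyst intermediate B (K3 = 470 /M, k3 = 6.8 × 10⁵ /M/s)
    coupling partner + catalyst intermediate B → free catalyst + second product (k4 = 18000 /M/s)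
    target + free catalyst ⇌ isomer of the product + free catalyst, rate k5*[free catalyst]*[target] forward; the back reaction follows from the equilibrium constant (K5 = 2.5, k5 = 33000 /M/s)
    starting material + coupling partner → uncatalysed product (k6 = 44 /M/s)

- which of these there is most of at the end, counted by the starting material in it, summer (uncatalysed product / target / isomer of the product / starting material)
- which of these there is most of at the end, counted by the starting material in it, noon (uncatalysed product / target / isomer of the product / starting material)
- the largest of these amounts at the end, in percent of the starting material charged, summer
- the largest of these amounts at the end, in percent of the starting material charged, noon

Coupling partner leaves by reaction with catalyst intermediate A to target, with catalyst intermediate B to second product, or directly with starting material to uncatalysed product. Call d, the diverted share, the fraction of consumed coupling partner that ends in second product. The charges of starting material and coupling partner are equal and the catalyst is a trace, so once coupling partner is consumed, the fraction of starting material left equals d.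

The first extreme is the flask frozen at its charge. Catalyst intermediate A is released at 21.7 /s and drained by coupling partner at 14.5 /s, so it stands at quasi-steady state at 0.359 of free catalyst. Catalyst intermediate B is released far faster than it is drained, so it stands at equilibrium. Free catalyst is then 54.7% of the catalyst in summer and 36.1% at noon. In summer coupling partner decays with the pseudo-first-order constant 0.0736 /s, and d is 31.4%.

The second extreme is the summer flask with coupling partner just gone and starting material down to that fraction. The constant is then 0.0467 /s and d is 48.2%, higher than at the charge. Replacing the curve by its midpoint gives the mean diverted share 39.8%, give or take 8.4 percentage points. The mean constant leaves 9.02% of coupling partner at the end, so this reckoning puts summer starting material at 45.2%.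

At noon the same steps give, at the charge, the constant 0.0866 /s and a d of 52.9%, and with coupling partner just gone the constant 0.0738 /s and a d of 60.3%. The mean is 56.6%, and starting material stands at 58.3%. Split at the starting rates, the consumed part gives a summer catalysed portion near 30.9%, less than the starting material left. The noon uncatalysed portion is near 22.5%, again less than the starting material left. So this reckoning names starting material in both flasks.

The forecast names starting material for summer at 45% and starting material for noon at 60%, holding that the larger charge of second substrate at noon “ties up more catalyst and diverts more coupling partner”. Its noon figure stands above the 58.3% of this reckoning.

The simulation gives starting material at 41.8% in summer and starting material at 57.5% at noon. Neither flask is at rest at 40.0 s: summer keeps 9.61% of its coupling partner and noon 4.4%. By 400 s coupling partner stands at 0% in summer and 0% at noon. Starting material there reads 36.3% in summer, against a mean diverted share of 39.8%, and 55.7% at noon, against 56.6%. Target and isomer of the product still shift by then: summer target falls to 11.5% while its isomer rises to 28.6%, and noon isomer rises to 16.6%.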